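**Plan**
- Retrosynthesis: the C-5–prenyl bond (Stille coupling) and the methyl on O-2 are removed first, leading back to centrosymmetric 2,5-dihydroxy-3,6-di(indol-3-yl)-1,4-benzoquinone. The ring is then cut twice, at C-1–C-6 and C-4–C-3, to two molecules of ethyl indol-3-ylpyruvate, made from indole.
- Enabling feature: the six ring carbons are two identical three-carbon units, indolyl-C–C(O)–C(O) (C-3/C-2/C-1 and C-6/C-5/C-4), joined head to tail. Each ester carbon can therefore be acylated onto the acidic indolylmethylene carbon of the other unit, as in the presumed biosynthesis.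
- Forward: indole is alkylated at C-3 with a nitrosoalkene and the oxime is removed. A double Claisen/Dieckmann dimerisation then builds the quinone ring, the only ring made, directly at the quinone oxidation level.
- The symmetric dihydroxyquinone is desymmetrised by mono-triflation, the other OH is methylated, and the triflate is exchanged for prenyl.
- Stereochemistry: the target has no stereocentre and no stereogenic double bond, so nothing has to be set.

Key step: step 3

Remarks on the chemistry: 6 is written as the keto tautomer although it should exist largely as the (Z)-enol. 8 and 9 are written as 2-hydroxy-1,4-quinone tautomers. The oxime geometry of 2 and 4 is left open because the oxime is removed in step 2.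

Step 1
Reactants: 1 indole; 2 ethyl 3-bromo-2-(hydroxyimino)propanoate
Product: 4 ethyl 2-(hydroxyimino)-3-(1H-indol-3-yl)propanoate, via ethyl 2-nitrosoprop-2-enoate 3 (not isolated)
Conditions: Na2CO3, CH2Cl2, rt (1 in excess)
Reagents that add atoms: none
Why: Base-induced 1,4-elimination of HBr from 2 should give the transient nitrosoalkene 3, a strong Michael acceptor that is trapped by the nucleophilic C-3 of indole (conjugate addition with rearomatisation) to give the 3-alkylated oxime; no stereocentre is formed.

Step 2
Reactants: 4 ethyl 2-(hydroxyimino)-3-(1H-indol-3-yl)propanoate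
Product: 6 ethyl 3-(1H-indol-3-yl)-2-oxopropanoate, via imino ester 5 (not isolated)
Conditions: TiCl3 (aq.), NH4OAc, THF/H2O, rt; then 1 M HCl
Reagents that add atoms: water, O
Why: Trivalent titanium should cleave the N–O bond of the oxime reductively to the imine 5, which is hydrolysed in the aqueous medium to the α-keto ester (reductive deoximation), the indole and the ester being inert to these conditions; no stereocentre is formed.

Step 3
Reactants: 6 ethyl 3-(1H-indol-3-yl)-2-oxopropanoate (two molecules)
Product: 8 2,5-dihydroxy-3,6-di(1H-indol-3-yl)cyclohexa-2,5-diene-1,4-dione, via open-chain trioxohexanoate 7 (not isolated)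
Conditions: NaH (1.05 equiv per ester), degassed THF, 0 °C, then 65 °C, Ar; aq. HCl work-up
Reagents that add atoms: none
Why: Proposed new method: complete conversion of 6 into its sodium enolate removes the C-2 ketone as an aldol acceptor, so the only electrophile left is the ester carbonyl; C-3 of one enolate should then be acylated by the ester of a second (intermolecular Claisen condensation, loss of ethoxide) to give 7, whose second enolate carbon C-6 attacks the remaining ester in a Dieckmann condensation and, after loss of the second ethoxide, gives the dianion of 8 directly at the quinone oxidation level. The closest known reaction type is the Claisen–Dieckmann self-condensation of dialkyl succinates to succinylsuccinates, and the step copies the head-to-tail union of two indolylpyruvoyl units in the presumed biosynthesis of the bis-indolylquinones; it has not been shown on arylpyruvate esters, which under catalytic base tend to follow an aldol–lactonisation path. The six-membered carbocycle closes in a 6-exo-trig mode (enolate carbon onto ester carbonyl), a favoured closure. No stereocentre is created, since both indole-bearing carbons end sp2. The selectivity needed is C-acylation over aldol addition and over O-acylation; it should be secured by the stoichiometric base (no keto form present), by the reversibility of any enol ester or pyrandione lactone under ethoxide, and by the irreversible deprotonation of each C-acylation product, which makes the doubly vinylogous carboxylate dianion of 8 the thermodynamic sink, while the identity of the two partners removes any cross-selectivity problem.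

Step 4
Reactants: 8 2,5-dihydroxy-3,6-di(1H-indol-3-yl)cyclohexa-2,5-diene-1,4-dione
Product: 9 4-hydroxy-2,5-di(1H-indol-3-yl)-3,6-dioxocyclohexa-1,4-dien-1-yl trifluoromethanesulfonate
Conditions: Tf2O (1.0 equiv, slow addition), i-Pr2NEt (2.2 equiv), CH2Cl2, −78 °C; dilute HCl work-up
Reagents that add atoms: trifluoromethanesulfonic anhydride, O=S(=O)(OS(=O)(=O)C(F)(F)F)C(F)(F)F
Why: O-Sulfonylation of a vinylogous acid: the dianion of 8 is far more nucleophilic than the monoanion of 9, whose remaining oxygen is deactivated by the new triflate, so one equivalent of Tf2O at low temperature should stop at the mono-triflate, and the indole N–H, not deprotonated by the amine, should stay untouched.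

Step 5
Reactants: 9 4-hydroxy-2,5-di(1H-indol-3-yl)-3,6-dioxocyclohexa-1,4-dien-1-yl trifluoromethanesulfonate
Product: 10 2,5-di(1H-indol-3-yl)-4-methoxy-3,6-dioxocyclohexa-1,4-dien-1-yl trifluoromethanesulfonate
Conditions: TMSCHN2 (1.3 equiv), CH2Cl2/MeOH (10:1), 0 °C
Reagents that add atoms: trimethylsilyldiazomethane, C[Si](C)(C)C=[N+]=[N-]
Why: The remaining hydroxyquinone OH is a vinylogous carboxylic acid that protonates the diazoalkane and should be O-methylated (diazoalkane esterification) to the 2-methoxy-1,4-quinone, the far less acidic indole N–H and the triflate being left alone under these cold neutral conditions.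

Step 6
Reactants: 10 2,5-di(1H-indol-3-yl)-4-methoxy-3,6-dioxocyclohexa-1,4-dien-1-yl trifluoromethanesulfonate; 11 tributyl(3-methylbut-2-en-1-yl)stannane
Product: 12 3,6-di(1H-indol-3-yl)-2-methoxy-5-(3-methylbut-2-en-1-yl)cyclohexa-2,5-diene-1,4-dione
Conditions: Pd2(dba)3 (5 mol %), AsPh3 (20 mol %), LiCl (3 equiv), NMP, 50 °C
Reagents that add atoms: none
Why: Stille coupling: oxidative addition of zerovalent palladium into the vinylogous acyl triflate, transmetalation from the allylic stannane and reductive elimination at the less substituted allyl terminus should give the linear prenyl quinone, with the free N–H groups and the vinylogous methyl ester tolerated; no stereocentre is formed.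

**Compound list**
1 | indole | c1ccc2[nH]ccc2c1 | starting material
2 | ethyl 3-bromo-2-(hydroxyimino)propanoate | CCOC(=O)C(CBr)=NO | starting material
3 | ethyl 2-nitrosoprop-2-enoate | CCOC(=O)C(=C)N=O | intermediate
4 | ethyl 2-(hydroxyimino)-3-(1H-indol-3-yl)propanoate | CCOC(=O)C(Cc1c[nH]c2ccccc12)=NO | intermediate
5 | ethyl 2-imino-3-(1H-indol-3-yl)propanoate | CCOC(=O)C(=N)Cc1c[nH]c2ccccc12 | intermediate
6 | ethyl 3-(1H-indol-3-yl)-2-oxopropanoate | CCOC(=O)C(=O)Cc1c[nH]c2ccccc12 | intermediate
7 | ethyl 3,6-di(1H-indol-3-yl)-2,4,5-trioxohexanoate | CCOC(=O)C(=O)C(c1c[nH]c2ccccc12)C(=O)C(=O)Cc1c[nH]c2ccccc12 | intermediate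
8 | 2,5-dihydroxy-3,6-di(1H-indol-3-yl)cyclohexa-2,5-diene-1,4-dione | O=C1C(O)=C(c2c[nH]c3ccccc23)C(=O)C(O)=C1c1c[nH]c2ccccc12 | intermediate
9 | 4-hydroxy-2,5-di(1H-indol-3-yl)-3,6-dioxocyclohexa-1,4-dien-1-yl trifluoromethanesulfonate | O=C1C(O)=C(c2c[nH]c3ccccc23)C(=O)C(OS(=O)(=O)C(F)(F)F)=C1c1c[nH]c2ccccc12 | intermediate
10 | 2,5-di(1H-indol-3-yl)-4-methoxy-3,6-dioxocyclohexa-1,4-dien-1-yl trifluoromethanesulfonate | COC1=C(c2c[nH]c3ccccc23)C(=O)C(OS(=O)(=O)C(F)(F)F)=C(c2c[nH]c3ccccc23)C1=O | intermediate
11 | tributyl(3-methylbut-2-en-1-yl)stannane | CCCC[Sn](CCCC)(CCCC)CC=C(C)C | starting material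
12 | 3,6-di(1H-indol-3-yl)-2-methoxy-5-(3-methylbut-2-en-1-yl)cyclohexa-2,5-diene-1,4-dione | COC1=C(c2c[nH]c3ccccc23)C(=O)C(CC=C(C)C)=C(c2c[nH]c3ccccc23)C1=O | target

Total step count: 6. Longest linear sequence: 6 steps (1 → 4 → 6 → 8 → 9 → 10 → 12).

**Steps most likely to fail**

Step 3. The first intermolecular C-acylation between two anionic partners may be too slow. Proton leakage could then reopen the aldol–lactonisation channel, or air oxidation of the electron-rich enolate could take over. The fallback sets out from indole 1 and comes back at 8, replacing steps 1 to 3 by known chemistry that forms the indole–quinone bonds instead of the ring bonds. Indole 1 is added to commercial 2,5-dichloro-1,4-benzoquinone under acid promotion (HCl, THF, rt) with re-oxidation by DDQ in the same flask, which should give 2,5-dichloro-3-(1H-indol-3-yl)cyclohexa-2,5-diene-1,4-dione F1. A second acid-promoted addition of 1 and DDQ oxidation should give 2,5-dichloro-3,6-di(1H-indol-3-yl)cyclohexa-2,5-diene-1,4-dione F2. Exchange of both vinylogous acyl chlorides with NaOH in aqueous MeOH at reflux, then acidification, should give 8.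

Step 4. The first and second sulfonylations may not be discriminated (bis-triflate formation), and the vinylogous acyl triflate may be lost by hydrolysis on work-up. The fallback sets out from 8 and comes back at 10, replacing steps 4 and 5; it desymmetrises by hydrolysis of a bis-ether instead of by kinetic mono-sulfonylation. Exhaustive O-methylation of 8 (excess TMSCHN2, CH2Cl2/MeOH) should give 3,6-di(1H-indol-3-yl)-2,5-dimethoxycyclohexa-2,5-diene-1,4-dione F3. Mono-hydrolysis with one equivalent of aqueous NaOH in THF should stop at 2-hydroxy-3,6-di(1H-indol-3-yl)-5-methoxycyclohexa-2,5-diene-1,4-dione F4, because the anionic product is deactivated toward a second addition–elimination. Triflation of the single OH (Tf2O, pyridine, CH2Cl2, −78 °C) should then give 10.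

Step 6. Allylic transposition during transmetalation or reductive elimination may give the branched 1,1-dimethylallyl isomer, and the stannane may be lost by protodestannylation. The fallback sets out from 10 and comes back at 12; it builds the prenyl group in two stages with no regiochemical ambiguity at the coupling. Stille coupling of 10 with allyltributylstannane (Pd2(dba)3, AsPh3, LiCl, NMP, 50 °C) should give 3,6-di(1H-indol-3-yl)-2-methoxy-5-(prop-2-en-1-yl)cyclohexa-2,5-diene-1,4-dione F5. Olefin cross-metathesis of F5 with excess 2-methyl-2-butene (second-generation Grubbs catalyst, CH2Cl2, 40 °C) should give 12.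

**Further compounds**
F1 | step 3 | 2,5-dichloro-3-(1H-indol-3-yl)cyclohexa-2,5-diene-1,4-dione | O=C1C(Cl)=C(c2c[nH]c3ccccc23)C(=O)C(Cl)=C1
F2 | step 3 | 2,5-dichloro-3,6-di(1H-indol-3-yl)cyclohexa-2,5-diene-1,4-dione | O=C1C(Cl)=C(c2c[nH]c3ccccc23)C(=O)C(Cl)=C1c1c[nH]c2ccccc12
F3 | step 4 | 3,6-di(1H-indol-3-yl)-2,5-dimethoxycyclohexa-2,5-diene-1,4-dione | COC1=C(c2c[nH]c3ccccc23)C(=O)C(OC)=C(c2c[nH]c3ccccc23)C1=O
F4 | step 4 | 2-hydroxy-3,6-di(1H-indol-3-yl)-5-methoxycyclohexa-2,5-diene-1,4-dione | COC1=C(c2c[nH]c3ccccc23)C(=O)C(O)=C(c2c[nH]c3ccccc23)C1=O
F5 | step 6 | 3,6-di(1H-indol-3-yl)-2-methoxy-5-(prop-2-en-1-yl)cyclohexa-2,5-diene-1,4-dione | COC1=C(c2c[nH]c3ccccc23)C(=O)C(CC=C)=C(c2c[nH]c3ccccc23)C1=O
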